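In millimolar per day I kept one account, that of G, the limiting reagent. The gas D is held, and into a solution kept empty the gas step can deliver at most 367% of the charge by 4.0 d, more than the 49.4% the dissolving step can, so solid G stays through the run.

G 10 mM; D 0.59 mM (held); time 4.0 d

    D ⇌ J, rate k1*(csat - [J]) (k1 = 1.8 × 10⁻⁴ /s, csat = 0.59 mM)
    Z + J → Z.J (k2 = 0.031 /M/s)
    Z → X (k3 = 1.2 × 10⁻⁵ /s)
    Z.J ⇌ E (K4 = 0.83, k4 = 7.2 × 10⁻⁶ /s)
    G ⇌ Z, rate k5*(cs5 - [Z]) while solid is left; crystals form when [Z] > cs5 (cs5 = 1.3 mM, k5 = 1.1 × 10⁻⁵ /s)

- solid, in amounts per volume of the solution: G
- at the start none of J is dissolved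
- at the start none of G is in solution
- run time (flask): 4.0 d

- midnight: doubling the solubility in step 5, all else as stated
- autumn: doubling the saturation concentration of D, all else as stated
- dusk: doubling the dissolution coefficient of step 5, all else as stated
- spring: doubling the transfer coefficient of step 1, all else as stated

1. the Z.J standing at 4.0 d, as a percentage of the G charged
2. the change that raises the amount of Z.J at 4.0 d, in percent of the G charged most ("none" if none brings more than 2 percentage points) (midnight / autumn / dusk / spring / none)
3. amount of Z.J at 4.0 d, in percent of the G charged, after dusk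

I booked steady flows:

- J level: 0.557 mM
- pull of J on each Z (pseudo-first-order): 1.49 /d
- Z level: 0.355 mM
- settling time of Z: 0.287 d
- Z.J formed per day: 0.530 mM/d

I call this last flow, the pull of J times the Z level, the daily make. Z settles in a time short against the run, so I held these flows steady. The books at 4.0 d, in parts of the G charged:

- standing as Z: 3.55%
- gone to Z.J or E, the make over the run less the settling time: 1.97 mM, or 19.7%
- gone to X, in the ratio of the two pulls on Z: 13.7%
- still solid G: 63.1%

Z.J and E relax in a time short against the run, at a rate of 1.37 /d. So Z.J holds its equilibrium share of the total, 1.07 mM, plus a fixed surplus, 0.175 mM. That gave 12.5%.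

Ranked by make, the winner was midnight. After dusk, with J held, the make was 0.832 mM/d and the total 3.14 mM, giving 19.9%.

The forecast said 12.5% (12% to 13%), midnight, and 19.5% (18.8% to 20.2%) after dusk, on the ground that “Solid G outlasts the run in the base case and in dusk”. Its dusk figure stands below mine.

The simulation gave 12.5%, then midnight with a gain of 12 percentage points, and 19.4% after dusk.

To leave the range of the forecast, the charge or the time would have to move: in the runs, the Z.J standing moved by 5 points at 7.14 mM or 16.7 mM of G, and at 2.31 d or 5.72 d. The neighbouring flask, the same charge left until 6.0 d, lies past that last time. Its make is the same 0.530 mM/d, so its total is 3.03 mM, and the same equilibrium share and surplus give 18.3% as Z.J. That flask, simulated, held 18.3%.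

(The numbers of this flask stand for no real mixture; the flask was simulated.)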